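## The problem

Target 22 is a linear tridepside: three orsellinate-type rings, A (terminal, two free hydroxyls), B (central, one methoxy group) and C (methyl ester, one free hydroxyl), are joined by two aryl ester bonds that each run from the carbonyl on C1 of one ring to the C4 oxygen of the next. On every ring C1 carries the carbonyl, C2 and C4 carry oxygen and C6 carries a methyl group. There is no stereocentre, so the task is one of regiochemistry and chemoselectivity: six phenolic oxygens must end as two esters, one methyl ether and three free hydroxyls. Every acyl carbon lies between a methyl and an oxygen substituent, so the acids are slow to activate and their simple esters slow to saponify. Once formed, the depside bonds are open to phenoxide exchange and transesterification, so later steps must be neutral or mildly acidic. Ring B is the difficult ring, because its C2 and C4 oxygens must be told apart and, in a conventional synthesis, its hindered acid has to be freed and then activated. The feature that opens another way is that on ring B the carbonyl carbon on C1 and the methyl carbon on C6 are neighbours, with the C2 methoxy group beside them. Both carbons can therefore be delivered as one two-carbon unit across a C1–C6 aryne, and the methoxy group decides which end goes where.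

## Retrosynthesis

**22 to 21.** The last cut is at the two O–benzyl bonds of ring A. A ring A acid with free hydroxyls would acylate itself, so both must be masked. Benzyl ethers are chosen because hydrogenolysis is the one deprotection that touches neither depside bond; silyl or acetal masks would need fluoride or acid on a molecule with two aryl esters. The forward step only requires that aryl esters survive hydrogenolysis.

**21 to 17 and 19.** The ester C–O bond between the ring A carbonyl and the ring B C4 oxygen is cut next. Cutting the inner ester first would require an A–B acid whose hindered carboxyl is activated while an aryl ester sits in the same molecule. Cutting the outer ester first leaves phenol 17, whose ring B C4 hydroxyl is the only hydroxyl not held in a hydrogen bond, and acid 19, which has no other acylatable group. Acid 19 is two routine steps (via 18) from 14, the same commercial ester that serves as ring C. The forward reaction must acylate a phenol with a di-ortho-substituted acid, for which mixed-anhydride activation is the established method in depside chemistry.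

**17 to 16.** The ring B C4 hydroxyl is traced to its triisopropylsilyl ether. This group tolerates an organolithium at low temperature, dilute acid and light, and its bulk and poor coordinating ability are used when the aryne precursor is assembled.

**16 to 13 and 14.** The B–C ester C–O bond is cut and, in the same move, the ring B methyl carbon is reconnected to the carbonyl carbon, giving benzocyclobutenone 13. The neighbouring cut, free ring B acid plus phenol, would require that acid to be released from a hindered ester and then activated. Opening 13 instead gives ketene 15, an acylating agent formed under neutral conditions and captured by the only unchelated hydroxyl of unprotected 14; the CH2 group ends as the C6 methyl. Ketone 13 is the hydrolysis product of acetal 12. The forward reaction must break the C(=O)–CH2 bond of the four-membered ring, and the ketene must be caught by a phenol before it does anything else.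

**12 to 8 and 9.** The four-membered ring is cut at the bonds from C6 to CH2 and from C1 to the acetal carbon, leaving aryne 11 and ketene acetal 9. Other ways of closing a benzocyclobutenone presuppose a ring B that already carries a carbon substituent in the right place. The aryne cut removes both carbon substituents at once and reduces ring B to a tri-oxygenated benzene with iodide at C1 and triflate at C6 (compound 8). The forward reaction must place the acetal carbon on C1, next to the methoxy group, and not on C6; the inductive effect of the C2 methoxy group on the aryne is relied on for this.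

**8 to 1 and 2.** The triflate is traced to phenol 7 and the iodine to lithiation of 4 (via 5, giving 6). Electrophilic iodination of 3 would be two steps shorter, but it would have to choose among three activated ring positions, of which only the one between hydroxyl and methoxy is wanted. Directed metalation is preferred because the carbon between the methoxy and methoxymethoxy groups of 4 is the only one flanked by two coordinating oxygens. Compound 4 comes from 3, and 3 from mono-silylation of symmetrical 1 with 2.

## Roads not taken

**Alternative 1:** The cut lies inside ring C. Bonds C1–C6 and C3–C4 are broken, which reduces the ring to methyl acetoacetate A1 and methyl crotonate A2. Forward, NaOMe in MeOH would join A1 and A2 by Michael addition (C1–C6) and Dieckmann condensation (C3–C4) and so give racemic methyl trans-2-methyl-4,6-dioxocyclohexane-1-carboxylate A3. The C4 enol oxygen of A3 would be acylated by a ring B acid derivative, and ring C would be dehydrogenated at the end.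
- Merits: A1 and A2 are cheap, the ring forms in one pot without a cryogenic step and scales easily, and the C4 oxygen is distinguished from the C2 oxygen without a protecting group.
- Weak points: the ring it builds is, after aromatisation, 14, which can be bought. The two stereocentres of A3 are made only to be destroyed. An enol ester of a 1,3-dione is a vinylogous anhydride and would have to survive the attachment of ring A without acyl transfer or oxygen-to-carbon acyl migration. The final dehydrogenation would have to be carried out beside two electron-rich rings and two aryl esters. Ring B, the real difficulty, is not addressed.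
- Comparison: in cost and robustness of ring construction this chemistry is better than anything in the chosen plan. Against that, the chosen plan needs no ring C construction at all and spends its effort on ring B.

**Alternative 2:** The cut is at the ring A C1–carbonyl bond and the carbonyl–oxygen bond to ring B C4. The A–B ester is assembled from 1,5-bis(benzyloxy)-2-iodo-3-methylbenzene A4, carbon monoxide A5 and the B–C phenol A6, which is the same compound as 17. Forward, Pd(OAc)2, Xantphos and Et3N would combine A4, A5 and A6 to give the dibenzyl ether A7, which is the same compound as 21; no ring is closed.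
- Merits: the hindered ring A acid is never made or activated, so the forcing saponification of step 11 disappears. For the A–B junction it is arguably the more elegant construction and about as short.
- Weak points: oxidative addition of zerovalent palladium into the electron-rich iodide A4, flanked by methyl and benzyloxy groups, is slow. The resulting di-ortho-substituted acylpalladium must be intercepted by a phenol made electron-poor by its para ester, so reduction of the iodide and decarbonylation become competitive. The method also supplies nothing for ring B or the B–C bond: it needs A6 from elsewhere, and A4 needs its own preparation.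
- Comparison: the chosen plan sets the predictability of anhydride coupling at an unhindered phenol against the better economy of this junction, and places its key step where the structural problem lies.

**Alternative 3:** The cut is at ring B bonds C5–C6 and C3–C4. Ring B is built by inverse-demand cycloaddition of a 2-pyrone that already carries ring C as its ester, with the ring C hydroxyl masked as benzyl ether: 3-(benzyloxy)-4-(methoxycarbonyl)-5-methylphenyl 4-methoxy-6-methyl-2-oxo-2H-pyran-5-carboxylate A8. Forward, A8 is heated with 1,1-bis(trimethylsilyloxy)ethene A9. The cycloadduct would lose its lactone bridge as gas and one silyloxy group by elimination, and work-up would give methyl 2-(benzyloxy)-4-[(4-hydroxy-2-methoxy-6-methylbenzoyl)oxy]-6-methylbenzoate A10. Hydrogenolysis of A10 would then give 17.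
- Merits: the B–C ester is made before ring B exists, ring B appears in A10 with its C4 hydroxyl already free, and neither organolithium nor light is needed. In these respects it is better than the chosen plan, which needs a silyl ether and its removal.
- Weak points: the diene of A8 carries a donor methoxy group at C4 and a methyl at the terminus that must bond to the nucleophilic CH2 of A9, both of which lower its reactivity in the inverse-demand mode. A8 needs its own multi-step synthesis, pyrone ring included, and ring C needs a benzyl ether put on and taken off.
- Comparison: both routes bring in two ring B carbons with a ketene acetal. The chosen plan sets against this one a cycloaddition partner (8) reached from a commercial phenol, and regiocontrol by the methoxy group that has direct precedent in its own substrate class.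

Key step: step 6

Remark on the chemistry: the target has no stereocentre, so no step sets or preserves configuration; for step 8 the photochemical mode of ring opening is assumed, since it runs at room temperature.

## Route

Step 1
Reactants: 1 5-methoxyresorcinol; 2 triisopropylsilyl chloride
Product: 3 3-methoxy-5-(triisopropylsilyloxy)phenol
Conditions: imidazole, DMF, 0 °C to rt
Reagents that add atoms: none
Why: Statistical mono-O-silylation of a symmetrical diphenol (imidazole-promoted silyl ether formation); unreacted 1 and the bis-silyl ether should be separable and recyclable.

Step 2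
Reactants: 3 3-methoxy-5-(triisopropylsilyloxy)phenol
Product: 4 1-methoxy-3-(methoxymethoxy)-5-(triisopropylsilyloxy)benzene
Conditions: MOMCl, i-Pr2NEt, CH2Cl2, 0 °C to rt
Reagents that add atoms: chloromethyl methyl ether, COCCl
Why: O-Alkylation of the remaining phenol (methoxymethyl ether formation); the acetal oxygen is installed as the directing group for step 3 and the aryl silyl ether is untouched.

Step 3
Reactants: 4 1-methoxy-3-(methoxymethoxy)-5-(triisopropylsilyloxy)benzene
Product: 6 2-iodo-1-methoxy-3-(methoxymethoxy)-5-(triisopropylsilyloxy)benzene, via aryllithium 5 (not isolated)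
Conditions: n-BuLi, THF, 0 °C; then I2, -78 °C to rt
Reagents that add atoms: iodine, [I][I]
Why: Directed ortho-metalation followed by iodine quench; the carbon between the methoxy and methoxymethoxy groups is the only one flanked by two coordinating oxygens, and the positions next to the bulky, poorly coordinating silyloxy group should not be metalated.

Step 4
Reactants: 6 2-iodo-1-methoxy-3-(methoxymethoxy)-5-(triisopropylsilyloxy)benzene
Product: 7 2-iodo-3-methoxy-5-(triisopropylsilyloxy)phenol
Conditions: conc. HCl (cat.), MeOH/THF, 40 °C
Reagents that add atoms: none
Why: Acid-catalysed acetal exchange removes the methoxymethyl ether; aryl triisopropylsilyl ethers and the aryl iodide should tolerate dilute methanolic acid at this temperature.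

Step 5
Reactants: 7 2-iodo-3-methoxy-5-(triisopropylsilyloxy)phenol
Product: 8 2-iodo-3-methoxy-5-(triisopropylsilyloxy)phenyl trifluoromethanesulfonate
Conditions: Tf2O, pyridine, CH2Cl2, 0 °C
Reagents that add atoms: trifluoromethanesulfonic anhydride, O=S(=O)(OS(=O)(=O)C(F)(F)F)C(F)(F)F
Why: O-Sulfonylation of the phenol, the usual way to 2-iodoaryl triflates as aryne precursors.

Step 6
Reactants: 8 2-iodo-3-methoxy-5-(triisopropylsilyloxy)phenyl trifluoromethanesulfonate; 9 1,1-dimethoxyethene
Product: 12 2,8,8-trimethoxy-4-(triisopropylsilyloxy)bicyclo[4.2.0]octa-1,3,5-triene (ring B benzocyclobutenone dimethyl acetal), via aryllithium 10 (not isolated), via aryne 11 (not isolated)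
Conditions: 9 (3 equiv), n-BuLi, THF, -78 °C
Reagents that add atoms: none
Why: Iodine-lithium exchange at C1 should outrun attack of n-BuLi on the triflate or on 9 and give aryllithium 10, which loses LiOTf at -78 °C to give the C1-C6 aryne 11. The C2 methoxy group withdraws inductively and distorts the aryne, so the nucleophilic CH2 terminus of 9 bonds to the remote carbon C6 and negative charge builds at C1 beside the methoxy group. The aryl anion then collapses onto the dimethoxycarbenium carbon (4-exo-trig closure of the zwitterion), so the four-membered ring forms by a stepwise formal [2+2] cycloaddition. The closest known reaction type is the [2+2] cycloaddition of 3-alkoxybenzynes, generated from 2-iodo-3-alkoxyaryl triflates with n-BuLi, with ketene acetals, which gives benzocyclobutenone acetals with the acetal carbon next to the alkoxy group. No stereocentre is formed. The step needs regioselectivity (acetal carbon on C1, CH2 on C6) and chemoselectivity (capture of the aryne by 9 before butyl- or aryllithium adds to it); the first rests on the C2 methoxy group, against which the C4 silyloxy group, meta to C6 and para to C1, has only a weak influence, and the second on an excess of 9 being present before n-BuLi is added.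

Step 7
Reactants: 12 2,8,8-trimethoxy-4-(triisopropylsilyloxy)bicyclo[4.2.0]octa-1,3,5-triene
Product: 13 5-methoxy-3-(triisopropylsilyloxy)bicyclo[4.2.0]octa-1,3,5-trien-7-one
Conditions: 1 M aq. HCl, THF, rt
Reagents that add atoms: water, O
Why: Acid-catalysed acetal hydrolysis through an oxocarbenium ion stabilised by the ortho methoxy and para silyloxy groups; the aryl silyl ether should be stable to dilute aqueous acid at room temperature.

Step 8
Reactants: 13 5-methoxy-3-(triisopropylsilyloxy)bicyclo[4.2.0]octa-1,3,5-trien-7-one; 14 methyl orsellinate (methyl 2,4-dihydroxy-6-methylbenzoate)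
Product: 16 methyl 2-hydroxy-4-{[2-methoxy-6-methyl-4-(triisopropylsilyloxy)benzoyl]oxy}-6-methylbenzoate, via ortho-quinoid ketene 15 (not isolated)
Conditions: hν (350 nm), 14 (3 equiv), dry MeCN, rt
Reagents that add atoms: none
Why: Photochemical cleavage of the C(=O)-CH2 bond (formal 4π ring opening) gives ketene 15, the unchelated C4 hydroxyl of 14 adds to the ketene carbon and tautomerisation restores ring B with the former CH2 as the C6 methyl (the known benzocyclobutenone to ortho-toluate reaction with hydroxylic traps); the C2 hydroxyl of 14 is held in a hydrogen bond to its ester, and untrapped ketene recloses to 13.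

Step 9
Reactants: 16 methyl 2-hydroxy-4-{[2-methoxy-6-methyl-4-(triisopropylsilyloxy)benzoyl]oxy}-6-methylbenzoate
Product: 17 methyl 2-hydroxy-4-[(4-hydroxy-2-methoxy-6-methylbenzoyl)oxy]-6-methylbenzoate
Conditions: TBAF, AcOH, THF, 0 °C
Reagents that add atoms: none
Why: Fluoride cleavage of an aryl silyl ether, buffered with acetic acid so that no free phenoxide can exchange into the depside bond, which is in addition shielded by its two ortho substituents.

Step 10
Reactants: 14 methyl orsellinate
Product: 18 methyl 2,4-bis(benzyloxy)-6-methylbenzoate
Conditions: BnBr (2.5 equiv), K2CO3, DMF, 60 °C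
Reagents that add atoms: benzyl bromide, BrCc1ccccc1
Why: Williamson etherification of both phenols; the chelated C2 hydroxyl needs DMF and warming but should be benzylated with excess benzyl bromide.

Step 11
Reactants: 18 methyl 2,4-bis(benzyloxy)-6-methylbenzoate
Product: 19 2,4-bis(benzyloxy)-6-methylbenzoic acid
Conditions: KOH, DMSO/H2O, 90 °C; then aq. HCl
Reagents that add atoms: potassium hydroxide, [K+].[OH-]
Why: Saponification of a di-ortho-substituted methyl benzoate, which needs hot hydroxide in aqueous DMSO; the benzyl ethers are stable and the acid is freed on acidification.

Step 12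
Reactants: 17 methyl 2-hydroxy-4-[(4-hydroxy-2-methoxy-6-methylbenzoyl)oxy]-6-methylbenzoate; 19 2,4-bis(benzyloxy)-6-methylbenzoic acid
Product: 21 methyl 4-[(4-{[2,4-bis(benzyloxy)-6-methylbenzoyl]oxy}-2-methoxy-6-methylbenzoyl)oxy]-2-hydroxy-6-methylbenzoate, via mixed anhydride 20 (not isolated)
Conditions: (CF3CO)2O, toluene, rt
Reagents that add atoms: none
Why: Mixed-anhydride esterification as used for depsides: trifluoroacetic anhydride turns 19 into acyl trifluoroacetate 20, an acylium equivalent that a di-ortho-substituted acid can still form, and 20 acylates the unhindered ring B C4 hydroxyl of 17 while the ring C hydroxyl is deactivated by its hydrogen bond to the methyl ester.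

Step 13
Reactants: 21 methyl 4-[(4-{[2,4-bis(benzyloxy)-6-methylbenzoyl]oxy}-2-methoxy-6-methylbenzoyl)oxy]-2-hydroxy-6-methylbenzoate
Product: 22 methyl 4-({4-[(2,4-dihydroxy-6-methylbenzoyl)oxy]-2-methoxy-6-methylbenzoyl}oxy)-2-hydroxy-6-methylbenzoate (target)
Conditions: H2 (1 atm), 10% Pd/C (palladium on carbon), EtOAc, rt
Reagents that add atoms: none
Why: Catalytic hydrogenolysis of the two benzyl aryl ethers under neutral conditions; the aryl esters, the methyl ester and the methyl ether should be inert.

## Compound list

1 | 5-methoxyresorcinol | COc1cc(O)cc(O)c1 | starting material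
2 | triisopropylsilyl chloride | CC(C)[Si](Cl)(C(C)C)C(C)C | starting material
3 | 3-methoxy-5-(triisopropylsilyloxy)phenol | COc1cc(O)cc(O[Si](C(C)C)(C(C)C)C(C)C)c1 | intermediate
4 | 1-methoxy-3-(methoxymethoxy)-5-(triisopropylsilyloxy)benzene | COCOc1cc(OC)cc(O[Si](C(C)C)(C(C)C)C(C)C)c1 | intermediate
5 | [2-methoxy-6-(methoxymethoxy)-4-(triisopropylsilyloxy)phenyl]lithium | COCOc1cc(O[Si](C(C)C)(C(C)C)C(C)C)cc(OC)c1[Li] | intermediate
6 | 2-iodo-1-methoxy-3-(methoxymethoxy)-5-(triisopropylsilyloxy)benzene | COCOc1cc(O[Si](C(C)C)(C(C)C)C(C)C)cc(OC)c1I | intermediate
7 | 2-iodo-3-methoxy-5-(triisopropylsilyloxy)phenol | COc1cc(O[Si](C(C)C)(C(C)C)C(C)C)cc(O)c1I | intermediate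
8 | 2-iodo-3-methoxy-5-(triisopropylsilyloxy)phenyl trifluoromethanesulfonate | COc1cc(O[Si](C(C)C)(C(C)C)C(C)C)cc(OS(=O)(=O)C(F)(F)F)c1I | intermediate
9 | 1,1-dimethoxyethene | C=C(OC)OC | starting material
10 | [2-methoxy-4-(triisopropylsilyloxy)-6-(trifluoromethylsulfonyloxy)phenyl]lithium | COc1cc(O[Si](C(C)C)(C(C)C)C(C)C)cc(OS(=O)(=O)C(F)(F)F)c1[Li] | intermediate
11 | 3-methoxy-5-(triisopropylsilyloxy)benzyne (ring B C1-C6 aryne) | COC1=CC(O[Si](C(C)C)(C(C)C)C(C)C)=CC#C1 | intermediate
12 | 2,8,8-trimethoxy-4-(triisopropylsilyloxy)bicyclo[4.2.0]octa-1,3,5-triene | COc1cc(O[Si](C(C)C)(C(C)C)C(C)C)cc2c1C(OC)(OC)C2 | intermediate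
13 | 5-methoxy-3-(triisopropylsilyloxy)bicyclo[4.2.0]octa-1,3,5-trien-7-one | COc1cc(O[Si](C(C)C)(C(C)C)C(C)C)cc2c1C(=O)C2 | intermediate
14 | methyl orsellinate (methyl 2,4-dihydroxy-6-methylbenzoate) | COC(=O)c1c(C)cc(O)cc1O | starting material
15 | [2-methoxy-6-methylidene-4-(triisopropylsilyloxy)cyclohexa-2,4-dien-1-ylidene]methanone (ortho-quinoid ketene) | COC1=CC(O[Si](C(C)C)(C(C)C)C(C)C)=CC(=C)C1=C=O | intermediate
16 | methyl 2-hydroxy-4-{[2-methoxy-6-methyl-4-(triisopropylsilyloxy)benzoyl]oxy}-6-methylbenzoate | COC(=O)c1c(C)cc(OC(=O)c2c(C)cc(O[Si](C(C)C)(C(C)C)C(C)C)cc2OC)cc1O | intermediate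
17 | methyl 2-hydroxy-4-[(4-hydroxy-2-methoxy-6-methylbenzoyl)oxy]-6-methylbenzoate | COC(=O)c1c(C)cc(OC(=O)c2c(C)cc(O)cc2OC)cc1O | intermediate
18 | methyl 2,4-bis(benzyloxy)-6-methylbenzoate | COC(=O)c1c(C)cc(OCc2ccccc2)cc1OCc1ccccc1 | intermediate
19 | 2,4-bis(benzyloxy)-6-methylbenzoic acid | Cc1cc(OCc2ccccc2)cc(OCc2ccccc2)c1C(=O)O | intermediate
20 | 2,4-bis(benzyloxy)-6-methylbenzoic trifluoroacetic anhydride | Cc1cc(OCc2ccccc2)cc(OCc2ccccc2)c1C(=O)OC(=O)C(F)(F)F | intermediate
21 | methyl 4-[(4-{[2,4-bis(benzyloxy)-6-methylbenzoyl]oxy}-2-methoxy-6-methylbenzoyl)oxy]-2-hydroxy-6-methylbenzoate | COC(=O)c1c(C)cc(OC(=O)c2c(C)cc(OC(=O)c3c(C)cc(OCc4ccccc4)cc3OCc3ccccc3)cc2OC)cc1O | intermediate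
22 | methyl 4-({4-[(2,4-dihydroxy-6-methylbenzoyl)oxy]-2-methoxy-6-methylbenzoyl}oxy)-2-hydroxy-6-methylbenzoate | COC(=O)c1c(C)cc(OC(=O)c2c(C)cc(OC(=O)c3c(C)cc(O)cc3O)cc2OC)cc1O | target

## Step count and risks

Total step count: 13. Longest linear sequence: 11 steps (steps 1 to 9, 12 and 13, from 5-methoxyresorcinol); steps 10 and 11 form the two-step side branch to ring A.

**Step 6 (key step).** The most likely failure is competitive addition of n-BuLi or of aryllithium 10 to the aryne, because a dimethyl ketene acetal is a weaker nucleophile than the silyl ketene acetals most often used. Leakage of regioselectivity is the second concern. The fallback gives up the aryne and builds ring B from 14 by classical depside chemistry, returning to the route at 17. Selective benzylation of the unchelated C4 hydroxyl of 14 (BnBr, K2CO3, acetone) would give methyl 4-(benzyloxy)-2-hydroxy-6-methylbenzoate F1. O-Methylation of the chelated hydroxyl (MeI, K2CO3, DMF) would give methyl 4-(benzyloxy)-2-methoxy-6-methylbenzoate F2. Hot KOH in aqueous DMSO would give 4-(benzyloxy)-2-methoxy-6-methylbenzoic acid F3. Trifluoroacetic anhydride coupling with a second portion of 14 would give methyl 4-{[4-(benzyloxy)-2-methoxy-6-methylbenzoyl]oxy}-2-hydroxy-6-methylbenzoate F4, and hydrogenolysis would give 17. This fallback is shorter than the main line but accepts saponification and activation of the hindered ring B acid.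

**Step 8.** The phenol of 14 is a weak nucleophile (para ester), so capture of the ketene may be slow. Reclosure to 13 would then dominate, and secondary photochemistry of the ketene or photo-Fries rearrangement of the aryl ester product could take over on prolonged irradiation. The fallback sets out from 13 and returns at 16; it gives up direct capture of the ketene by the phenol and forms the B–C ester by activation of a free acid instead. Irradiation of 13 in aqueous MeCN (hν 350 nm, rt), where water at high concentration is the trap, is the known opening of benzocyclobutenones in hydroxylic media and would give 2-methoxy-6-methyl-4-(triisopropylsilyloxy)benzoic acid F5. This would be coupled with 14 by the trifluoroacetic anhydride method of step 12 to give 16.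

**Step 9.** Even with buffering, transient phenoxide may attack the depside bond, leading to ester exchange or cleavage. The fallback sets out from 13 and returns at 21 by changing the order of events. Desilylation of 13 (TBAF, AcOH), where no ester is yet present, would give 3-hydroxy-5-methoxybicyclo[4.2.0]octa-1,3,5-trien-7-one F6. Acylation with 19 (trifluoroacetic anhydride, toluene) would give 5-methoxy-7-oxobicyclo[4.2.0]octa-1,3,5-trien-3-yl 2,4-bis(benzyloxy)-6-methylbenzoate F7. Irradiation of F7 with 14 as in step 8 would give 21 directly.

**Step 3.** Metalation beside the silyloxy group, followed by migration of silicon from oxygen to carbon, or attack of n-BuLi at silicon, would lower the yield of the wanted aryllithium. The fallback sets out from 3 and returns at 7, skipping 4 and 6: electrophilic ortho-iodination of phenol 3 (I2, NaHCO3, aqueous THF, 0 °C). This relies on the bulk of the silyl ether to shield both ring positions next to it, so that iodine enters at the carbon between hydroxyl and methoxy, and it makes no new compound.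

## Further compounds

F1 | step 6 | methyl 4-(benzyloxy)-2-hydroxy-6-methylbenzoate | COC(=O)c1c(C)cc(OCc2ccccc2)cc1O
F2 | step 6 | methyl 4-(benzyloxy)-2-methoxy-6-methylbenzoate | COC(=O)c1c(C)cc(OCc2ccccc2)cc1OC
F3 | step 6 | 4-(benzyloxy)-2-methoxy-6-methylbenzoic acid | COc1cc(OCc2ccccc2)cc(C)c1C(=O)O
F4 | step 6 | methyl 4-{[4-(benzyloxy)-2-methoxy-6-methylbenzoyl]oxy}-2-hydroxy-6-methylbenzoate | COC(=O)c1c(C)cc(OC(=O)c2c(C)cc(OCc3ccccc3)cc2OC)cc1O
F5 | step 8 | 2-methoxy-6-methyl-4-(triisopropylsilyloxy)benzoic acid | COc1cc(O[Si](C(C)C)(C(C)C)C(C)C)cc(C)c1C(=O)O
F6 | step 9 | 3-hydroxy-5-methoxybicyclo[4.2.0]octa-1,3,5-trien-7-one | COc1cc(O)cc2c1C(=O)C2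
F7 | step 9 | 5-methoxy-7-oxobicyclo[4.2.0]octa-1,3,5-trien-3-yl 2,4-bis(benzyloxy)-6-methylbenzoate | COc1cc(OC(=O)c3c(C)cc(OCc4ccccc4)cc3OCc3ccccc3)cc2c1C(=O)C2
F0 | step 3 | none | none
A1 | alternative 1 | methyl acetoacetate | COC(=O)CC(C)=O
A2 | alternative 1 | methyl (E)-crotonate | C/C=C/C(=O)OC
A3 | alternative 1 | methyl trans-2-methyl-4,6-dioxocyclohexane-1-carboxylate (racemic, one enantiomer drawn) | COC(=O)[C@H]1[C@H](C)CC(=O)CC1=O
A4 | alternative 2 | 1,5-bis(benzyloxy)-2-iodo-3-methylbenzene | Cc1cc(OCc2ccccc2)cc(OCc2ccccc2)c1I
A5 | alternative 2 | carbon monoxide | [C-]#[O+]
A6 | alternative 2 | methyl 2-hydroxy-4-[(4-hydroxy-2-methoxy-6-methylbenzoyl)oxy]-6-methylbenzoate (same compound as 17) | COC(=O)c1c(C)cc(OC(=O)c2c(C)cc(O)cc2OC)cc1O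
A7 | alternative 2 | methyl 4-[(4-{[2,4-bis(benzyloxy)-6-methylbenzoyl]oxy}-2-methoxy-6-methylbenzoyl)oxy]-2-hydroxy-6-methylbenzoate (same compound as 21) | COC(=O)c1c(C)cc(OC(=O)c2c(C)cc(OC(=O)c3c(C)cc(OCc4ccccc4)cc3OCc3ccccc3)cc2OC)cc1O
A8 | alternative 3 | 3-(benzyloxy)-4-(methoxycarbonyl)-5-methylphenyl 4-methoxy-6-methyl-2-oxo-2H-pyran-5-carboxylate | COC(=O)c1c(C)cc(OC(=O)C2=C(C)OC(=O)C=C2OC)cc1OCc1ccccc1
A9 | alternative 3 | 1,1-bis(trimethylsilyloxy)ethene | C=C(O[Si](C)(C)C)O[Si](C)(C)C
A10 | alternative 3 | methyl 2-(benzyloxy)-4-[(4-hydroxy-2-methoxy-6-methylbenzoyl)oxy]-6-methylbenzoate | COC(=O)c1c(C)cc(OC(=O)c2c(C)cc(O)cc2OC)cc1OCc1ccccc1
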